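**Plan**

1. The C12–C13 bond of the ethano linker is cut first (made as a C12=C13 alkene by Julia–Kocienski olefination, then saturated), which gives an east benzoxepane aldehyde (C13–C24, O20) and a west hydroazulene sulfone (C1′–C8a′, C12).
2. East half: ring B (C14, C15, C21–C24) carries O20 on C21 next to the quaternary C15 and para to the methyl-bearing C24, the pattern of (R)-carvone with oxygen in place of its isopropenyl group; the cuts are O20–C19 (oxepane), C15–C16 and C15–CH3 (enolate alkylations) and C14–C13 ([2,3]-Wittig–Still).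
3. Forward east: carvone is alkylated twice at C6, the side-chain alkene is epoxidized, the isopropenyl group is excised to the C21 hydroxyl, the oxepane is closed by 7-endo opening of the epoxide, and the enone is then turned into the C14 and C24 centres through an epoxide/Wharton/[2,3] relay and a directed epoxidation.
4. West half: the cuts are C6′=C7′ (ring-closing metathesis), C8′–C7′ (B-alkyl Suzuki), C5′–C12 (methylenation/hydroboration) and C1′–C8a′ (aldol); forward, (S)-limonene gives a cyclopentene carbaldehyde, then the cyclopentanol, then the seven-membered ring.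
5. Stereochemistry: C21 is carvone C5 and controls C15 (methylation anti to isopropenyl); C18 comes from the Shi catalyst; the C23 epoxide oxygen (trans to O20) is relayed to C14 and from there to C24; C3a′ is limonene C4 and controls C1′ (epoxide anti) and C8a′ (hydroboration); C5′ is set by convex-face hydroboration.

Key step: step 6

Remark: C12 and C13 are the linker carbons, C14 the ring carbon that bears the linker, C15 the quaternary fusion carbon, C16–C19 the oxepane carbons (C18 carbinol, C19 gem-dimethyl), O20 the ring oxygen, C21 the oxygen-bearing fusion carbon, C22 and C23 methylenes, C24 the tertiary carbinol; the west bicycle carries azulene locants with primes; an undefined centre in a SMILES string (3, 20–23) stands for both epimers.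

Step 1
Reactants: 1 (R)-(−)-carvone; 2 5-iodo-2-methylpent-2-ene
Product: 3 (5R)-2-methyl-6-(4-methylpent-3-en-1-yl)-5-(prop-1-en-2-yl)cyclohex-2-en-1-one (both C6 epimers)
Conditions: LiN(iPr)2, THF, −78 °C; then 2, DMPU, −78 to −20 °C
Reagents that add atoms: none
Why: Kinetic deprotonation gives the cross-conjugated α′-lithium enolate, which should be alkylated at C6 by the primary iodide in an SN2 enolate alkylation; the C6 configuration does not matter because this carbon is enolized again in step 2.

Step 2
Reactants: 3
Product: 4 (5S,6R)-2,6-dimethyl-6-(4-methylpent-3-en-1-yl)-5-(prop-1-en-2-yl)cyclohex-2-en-1-one (6-methyl trans to isopropenyl)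
Conditions: LiN(iPr)2, THF, −78 °C; then MeI, −78 to 0 °C
Reagents that add atoms: iodomethane, CI
Why: Second α′-enolate alkylation; iodomethane should enter the trisubstituted enolate anti to the neighbouring isopropenyl group, which sets the quaternary centre (future C15) with the methyl trans and the homoprenyl chain cis to isopropenyl.

Step 3
Reactants: 4
Product: 5 (5S,6R)-6-{2-[(2S)-3,3-dimethyloxiran-2-yl]ethyl}-2,6-dimethyl-5-(prop-1-en-2-yl)cyclohex-2-en-1-one
Conditions: 1,2:4,5-di-O-isopropylidene-β-L-erythro-2,3-hexodiulo-2,6-pyranose (0.3 equiv), KHSO5 (as 2KHSO5·KHSO4·K2SO4), K2CO3, Bu4NHSO4, MeCN/dimethoxymethane/aq. Na2B4O7 buffer, 0 °C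
Reagents that add atoms: potassium peroxymonosulfate, [K+].[O-]S(=O)(=O)OO
Why: Shi asymmetric epoxidation; the dioxirane formed from the L-fructose-derived ketone should epoxidize the electron-rich trisubstituted side-chain alkene faster than the isopropenyl group and the electron-poor enone and, through its spiro transition state, deliver oxygen to the face that gives the S oxirane carbon (future C18) under reagent control.

Step 4
Reactants: 5
Product: 7 (5R,6R)-5-acetoxy-6-{2-[(2S)-3,3-dimethyloxiran-2-yl]ethyl}-2,6-dimethylcyclohex-2-en-1-one, via methoxy hydroperoxide 6 (not isolated)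
Conditions: O3, CH2Cl2/MeOH, −78 °C; then Ac2O, Et3N, 4-(dimethylamino)pyridine, CH2Cl2, 0 to 23 °C
Reagents that add atoms: ozone, [O-][O+]=O; methanol, CO
Why: Ozonolysis followed by Criegee rearrangement; ozone should cleave the isopropenyl group in preference to the electron-poor enone alkene to give 6, whose peracetate rearranges by migration of the ring carbon from carbon to oxygen with retention, so that the new C–O bond (future C21–O20) stands where the isopropenyl group stood and the acetyl group of 7 is the former isopropenyl carbon with its methyl.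

Step 5
Reactants: 7
Product: 8 (5R,6R)-6-{2-[(2S)-3,3-dimethyloxiran-2-yl]ethyl}-5-hydroxy-2,6-dimethylcyclohex-2-en-1-one
Conditions: K2CO3 (0.2 equiv), MeOH, 0 °C
Reagents that add atoms: none
Why: Carbonate-catalysed transesterification with methanol should free the secondary alcohol without touching the oxirane, and the quaternary α-carbon rules out β-elimination towards C15.

Step 6
Reactants: 8
Product: 9 (3S,5aR,9aR)-3-hydroxy-2,2,5a,7-tetramethyl-2,3,4,5,5a,9a-hexahydro-1-benzoxepin-6(9H)-one (cis-fused oxepane enone)
Conditions: (+)-camphor-10-sulfonic acid (0.2 equiv), CH2Cl2, −20 to 0 °C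
Reagents that add atoms: none
Why: The sulfonic acid protonates the oxirane, the C19–O bond stretches towards the gem-dimethyl carbon, which carries most of the positive charge, and the C21 hydroxyl attacks C19 from the rear in a borderline SN1/SN2 opening. The closest known reaction type is the Brønsted-acid-promoted endo-selective cyclization of hydroxy epoxides at the tertiary carbon of trisubstituted epoxides, which gives 2,2-dimethyloxepan-3-ols. The oxepane is closed in the 7-endo-tet mode by the O20–C19 bond. No stereocentre is created: C19 is not stereogenic, C18 keeps the S configuration written by the Shi epoxidation because its C–O bond is not broken, and the cis ring fusion is already fixed by C15 and C21 of 8. The step needs 7-endo attack at C19 over 6-exo attack at C18; the two methyl groups at C19 direct the ionization under a non-nucleophilic Brønsted acid at low temperature, and the cis arrangement of hydroxyl and chain on the ring together with the quaternary C15 hold the chain within reach of the hydroxyl.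

Step 7
Reactants: 9
Product: 10 C18 tert-butyldimethylsilyl ether of 9
Conditions: t-BuMe2SiOSO2CF3, 2,6-lutidine, CH2Cl2, −78 to 0 °C
Reagents that add atoms: tert-butyldimethylsilyl trifluoromethanesulfonate, CC(C)(C)[Si](C)(C)OS(=O)(=O)C(F)(F)F
Why: Silyl ether formation with the silyl triflate should protect the hindered secondary C18 hydroxyl through the base, hydride and organolithium steps that follow; no stereocentre is touched.

Step 8
Reactants: 10
Product: 11 epoxy ketone (10 with a C23–C24 oxirane on the face of the C15 methyl group)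
Conditions: H2O2 (30% aq), NaOH, MeOH, 0 °C
Reagents that add atoms: hydrogen peroxide, OO
Why: Weitz–Scheffer nucleophilic epoxidation; hydroperoxide should add to C23 from the face opposite the C21–O20 bond, as 5-substituted cyclohexenones of the carvone type are attacked trans to the 5-substituent, which places the oxirane (C23 and C24) on the face of the C15 methyl group.

Step 9
Reactants: 11
Product: 12 allylic alcohol with C14=C24 alkene and C23 hydroxyl syn to the C15 methyl group
Conditions: N2H4·H2O, AcOH, MeOH, 0 to 23 °C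
Reagents that add atoms: none
Why: Wharton transposition; the hydrazone of the epoxy ketone collapses with loss of N2 to the allylic alcohol, and because the C23–O bond is never broken the carbinol keeps the configuration written in step 8.

Step 10
Reactants: 12
Product: 13 (tributylstannyl)methyl ether of 12
Conditions: KH, THF, 0 °C; then Bu3SnCH2I, 18-crown-6, 0 to 23 °C
Reagents that add atoms: (iodomethyl)tributylstannane, CCCC[Sn](CCCC)(CCCC)CI
Why: Williamson etherification of the potassium alkoxide with the primary iodide should give the stannylmethyl ether needed for the sigmatropic step; no stereocentre is touched.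

Step 11
Reactants: 13
Product: 14 homoallylic alcohol with the C13 hydroxymethyl group on C14 syn to the C15 methyl group and a C23=C24 alkene
Conditions: n-BuLi, THF, −78 to −20 °C
Reagents that add atoms: none
Why: [2,3]-Wittig–Still rearrangement; tin–lithium exchange gives the α-alkoxymethyllithium, which should rearrange suprafacially through a five-membered transition state so that the new C14–C13 bond forms on the ring face that carried the C23–O bond, which sets C14 and returns the alkene to C23=C24.

Step 12
Reactants: 14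
Product: 15 epoxy alcohol (14 with a C23–C24 oxirane syn to the hydroxymethyl group)
Conditions: VO(acac)2 (5 mol %), t-BuOOH, CH2Cl2, 0 to 23 °C
Reagents that add atoms: tert-butyl hydroperoxide, CC(C)(C)OO
Why: Hydroxyl-directed epoxidation of a homoallylic alcohol with the vanadium–hydroperoxide system should deliver oxygen to the alkene face syn to the C13 hydroxymethyl group, which sets C24 (and C23).

Step 13
Reactants: 15
Product: 16 diol with primary C13 hydroxyl and tertiary C24 hydroxyl syn to C13 (C18 silyl ether kept)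
Conditions: LiAlH4, THF, 0 to 23 °C
Reagents that add atoms: none
Why: Hydride opening of the trisubstituted epoxide (SN2, trans-diaxial) should occur at the less substituted C23 and leave the tertiary C24 alcohol with the configuration set in step 12.

Step 14
Reactants: 16
Product: 17 C13 aldehyde of 16 (β-hydroxy aldehyde)
Conditions: 2,2,6,6-tetramethylpiperidin-1-oxyl (10 mol %), PhI(OAc)2, CH2Cl2, 23 °C
Reagents that add atoms: none
Why: Oxoammonium-mediated oxidation should convert the primary alcohol into the aldehyde and leave the tertiary alcohol and the silyl ether alone, without epimerizing C14 under these non-basic conditions.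

Step 15
Reactants: 17
Product: 18 C24 triethylsilyl ether of 17
Conditions: Et3SiOSO2CF3, 2,6-lutidine, CH2Cl2, −78 °C
Reagents that add atoms: triethylsilyl trifluoromethanesulfonate, CC[Si](CC)(CC)OS(=O)(=O)C(F)(F)F
Why: Silyl ether formation at low temperature should mask the β-hydroxyl so that no retro-aldol cleavage can occur under the basic olefination conditions; no stereocentre is touched.

Step 16
Reactants: 19 (S)-(−)-limonene
Product: 21 2-[(1S)-4-methylcyclohex-3-en-1-yl]propan-1-ol (both C2 epimers), via borane 20 (not isolated)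
Conditions: 9-BBN, THF, 0 to 23 °C; then NaOH (aq), H2O2, 0 °C
Reagents that add atoms: 9-borabicyclo[3.3.1]nonane (in 20 only), B1C2CCCC1CCC2; hydrogen peroxide, OO
Why: Hydroboration–oxidation; 9-BBN should add to the 1,1-disubstituted isopropenyl alkene far faster than to the trisubstituted ring alkene and place boron on the terminal carbon, and the new stereocentre is of no consequence because it is removed in step 19.

Step 17
Reactants: 21
Product: 22 2-[(1S)-4-methylcyclohex-3-en-1-yl]propanoic acid (both C2 epimers)
Conditions: 2,2,6,6-tetramethylpiperidin-1-oxyl (20 mol %), PhI(OAc)2 (2.2 equiv), MeCN/H2O, 23 °C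
Reagents that add atoms: water, O
Why: Oxoammonium oxidation in aqueous acetonitrile should take the primary alcohol through the aldehyde hydrate to the carboxylic acid without touching the trisubstituted alkene.

Step 18
Reactants: 22
Product: 23 N-methoxy-N-methyl-2-[(1S)-4-methylcyclohex-3-en-1-yl]propanamide (both C2 epimers)
Conditions: MeNH(OMe)·HCl, 1-ethyl-3-(3-dimethylaminopropyl)carbodiimide hydrochloride, N-methylmorpholine, CH2Cl2, 0 to 23 °C
Reagents that add atoms: N,O-dimethylhydroxylamine hydrochloride, CNOC.Cl
Why: Carbodiimide-mediated amide coupling should give the Weinreb amide, which serves first as an enolate precursor and later as a ketone precursor.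

Step 19
Reactants: 23
Product: 24 N-methoxy-N,2-dimethyl-2-[(1S)-4-methylcyclohex-3-en-1-yl]propanamide
Conditions: LiN(iPr)2, THF, −78 °C; then MeI, −78 to −20 °C
Reagents that add atoms: iodomethane, CI
Why: Amide enolate alkylation; deprotonation removes the stereocentre next to the carbonyl and methylation should build the gem-dimethyl quaternary carbon (future C4′).

Step 20
Reactants: 24
Product: 26 (3S)-N-methoxy-N,2,2-trimethyl-6-oxo-3-(2-oxoethyl)heptanamide, via ozonide 25 (not isolated)
Conditions: O3, CH2Cl2, −78 °C; then PPh3, −78 to 23 °C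
Reagents that add atoms: ozone, [O-][O+]=O
Why: Ozonolysis with reductive work-up should cleave the only alkene to the keto aldehyde; the stereocentre (future C3a′) is not touched.

Step 21
Reactants: 26
Product: 27 2-[(1S)-2-formyl-3-methylcyclopent-2-en-1-yl]-N-methoxy-N,2-dimethylpropanamide
Conditions: piperidine, AcOH, toluene, 60 °C
Reagents that add atoms: none
Why: Amine-catalysed intramolecular aldol condensation; the enamine of the aldehyde should attack the methyl ketone to close the five-membered ring, and dehydration gives the conjugated cyclopentene carbaldehyde.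

Step 22
Reactants: 27
Product: 28 epoxy aldehyde (27 with the 2,3-oxirane trans to the amide side chain)
Conditions: H2O2 (30% aq), NaOH, MeOH, 0 °C
Reagents that add atoms: hydrogen peroxide, OO
Why: Weitz–Scheffer nucleophilic epoxidation of the enal; hydroperoxide should attack the ring face opposite the bulky quaternary side chain on the neighbouring carbon, which sets C1′ (oxygen trans to the side chain) and C8a′.

Step 23
Reactants: 28
Product: 29 2-[(1S,3S)-3-hydroxy-3-methyl-2-methylidenecyclopentyl]-N-methoxy-N,2-dimethylpropanamide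
Conditions: N2H4·H2O, AcOH, MeOH, 0 to 23 °C
Reagents that add atoms: none
Why: Wharton transposition of the epoxy aldehyde should give the tertiary allylic alcohol with an exocyclic methylene group, the C1′–O bond and hence its configuration being retained.

Step 24
Reactants: 29
Product: 31 2-[(1S,2S,3S)-3-hydroxy-3-methyl-2-(prop-2-en-1-yl)cyclopentyl]-N-methoxy-N,2-dimethylpropanamide, via borane 30 (not isolated)
Conditions: 9-BBN (2.5 equiv), THF, 0 to 23 °C; then CH2=CHBr, PdCl2(dppf) [dppf = 1,1′-bis(diphenylphosphino)ferrocene] (5 mol %), K3PO4 (aq), THF/DMF, 50 °C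
Reagents that add atoms: 9-borabicyclo[3.3.1]nonane (in 30 only), B1C2CCCC1CCC2; vinyl bromide, C=CBr
Why: Hydroboration followed by B-alkyl Suzuki–Miyaura coupling; 9-BBN should add to the exocyclic alkene from the face of the hydroxyl and the C3a′ hydrogen, away from the C1′ methyl and the quaternary side chain, which sets C8a′ with all three carbon substituents cis, and palladium-catalysed coupling of the borane with vinyl bromide gives the allyl group.

Step 25
Reactants: 31
Product: 32 4-[(1S,2S,3S)-3-hydroxy-3-methyl-2-(prop-2-en-1-yl)cyclopentyl]-2,4-dimethylpent-1-en-3-one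
Conditions: CH2=C(CH3)MgBr (3 equiv), THF, 0 to 23 °C
Reagents that add atoms: isopropenylmagnesium bromide, CC(=C)[Mg]Br
Why: Weinreb ketone synthesis; the Grignard reagent should add once to the amide through the stable magnesium chelate and give the isopropenyl ketone on work-up, the tertiary alkoxide being a spectator.

Step 26
Reactants: 32
Product: 33 (1S,3aS,8aS)-1-hydroxy-1,4,4,6-tetramethyl-2,3,3a,4,8,8a-hexahydroazulen-5(1H)-one
Conditions: second-generation Grubbs catalyst, (H2IMes)(PCy3)Cl2Ru=CHPh (5 mol %), CH2Cl2, 40 °C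
Reagents that add atoms: none
Why: Ring-closing metathesis between the allyl group and the 2-substituted enone alkene should close the seven-membered ring as the trisubstituted enone with loss of ethene, helped by the gem-dimethyl group and the cis arrangement of the two chains.

Step 27
Reactants: 33
Product: 34 (1S,3aS,8aS)-1,4,4,6-tetramethyl-5-methylidene-1,2,3,3a,4,5,8,8a-octahydroazulen-1-ol
Conditions: Cp2TiMe2 (3 equiv), toluene, 70 °C, dark
Reagents that add atoms: dimethyltitanocene, [CH3-].[CH3-].[Ti+4].c1cc[cH-]c1.c1cc[cH-]c1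
Why: Petasis methylenation; the non-basic titanium methylidene should convert the hindered ketone, which has no α-hydrogen but an acidic γ-position, into the exocyclic alkene without enolization.

Step 28
Reactants: 34
Product: 36 (1S,3aS,5R,8aS)-5-(hydroxymethyl)-1,4,4,6-tetramethyl-1,2,3,3a,4,5,8,8a-octahydroazulen-1-ol, via borane 35 (not isolated)
Conditions: 9-BBN, THF, 0 to 23 °C; then NaOH (aq), H2O2, 0 °C
Reagents that add atoms: 9-borabicyclo[3.3.1]nonane (in 35 only), B1C2CCCC1CCC2; hydrogen peroxide, OO
Why: Hydroboration–oxidation; 9-BBN should add to the less hindered exocyclic end of the diene with boron on the terminal carbon and deliver hydrogen to C5′ from the convex face of the cis-fused bicycle, the face of the ring-fusion hydrogens, which sets C5′ with the hydroxymethyl group on the face of the cyclopentane ring.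

Step 29
Reactants: 36
Product: 37 1-phenyl-1H-tetrazol-5-yl sulfide of 36 at C12
Conditions: 1-phenyl-1H-tetrazole-5-thiol, PPh3, iPrO2CN=NCO2iPr, THF, 0 to 23 °C
Reagents that add atoms: 1-phenyl-1H-tetrazole-5-thiol, Sc1nnnn1-c1ccccc1
Why: Mitsunobu thioetherification should replace the primary hydroxyl by the tetrazolyl thioether; the tertiary alcohol does not react.

Step 30
Reactants: 37
Product: 38 1-phenyl-1H-tetrazol-5-yl sulfone of 36 at C12
Conditions: (NH4)6Mo7O24·4H2O (10 mol %), H2O2 (30% aq), EtOH, 0 to 23 °C
Reagents that add atoms: hydrogen peroxide, OO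
Why: Molybdate-catalysed peroxide oxidation should take the sulfide to the sulfone faster than it epoxidizes the trisubstituted alkene.

Step 31
Reactants: 38; 18
Product: 39 C12=C13 alkene joining both halves (C18 tert-butyldimethylsilyl ether and C24 triethylsilyl ether; E drawn)
Conditions: 38, KN(SiMe3)2 (1.1 equiv), THF, −78 °C; then 18, −78 to 23 °C
Reagents that add atoms: none
Why: Julia–Kocienski olefination; the metalated tetrazolyl sulfone should add to the aldehyde and, after Smiles rearrangement and loss of SO2 and the tetrazolone anion, give the C12=C13 alkene, while addition of the aldehyde to the pre-formed anion at low temperature should avoid epimerization of C14 and β-elimination, and the alkene geometry is of no consequence.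

Step 32
Reactants: 39
Product: 40 C12–C13 saturated bis-silyl ether of the target
Conditions: 2-nitrobenzenesulfonylhydrazide, Et3N, CH2Cl2, 23 °C
Reagents that add atoms: none
Why: Diimide reduction; the concerted syn transfer of hydrogen should saturate the 1,2-disubstituted C12=C13 alkene far faster than the trisubstituted ring alkene and touches no stereocentre.

Step 33
Reactants: 40
Product: 41 (3S,5aS,6S,7R,9aR)-6-{2-[(1S,3aS,5R,8aS)-1-hydroxy-1,4,4,6-tetramethyl-1,2,3,3a,4,5,8,8a-octahydroazulen-5-yl]ethyl}-2,2,5a,7-tetramethyldecahydro-1-benzoxepine-3,7-diol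
Conditions: Bu4NF, THF, 23 to 50 °C
Reagents that add atoms: none
Why: Fluoride-mediated desilylation should remove the tert-butyldimethylsilyl and the triethylsilyl ether in one operation to give the target.

**Compound list**

1 | (R)-(−)-carvone | CC1=CC[C@H](CC1=O)C(C)=C | starting material
2 | 5-iodo-2-methylpent-2-ene | CC(C)=CCCI | starting material
3 | (5R)-2-methyl-6-(4-methylpent-3-en-1-yl)-5-(prop-1-en-2-yl)cyclohex-2-en-1-one (both C6 epimers) | CC1=CC[C@@H](C(C)=C)C(CCC=C(C)C)C1=O | intermediate
4 | (5S,6R)-2,6-dimethyl-6-(4-methylpent-3-en-1-yl)-5-(prop-1-en-2-yl)cyclohex-2-en-1-one | CC1=CC[C@@H](C(C)=C)[C@@](C)(CCC=C(C)C)C1=O | intermediate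
5 | (5S,6R)-6-{2-[(2S)-3,3-dimethyloxiran-2-yl]ethyl}-2,6-dimethyl-5-(prop-1-en-2-yl)cyclohex-2-en-1-one | CC1=CC[C@@H](C(C)=C)[C@@](C)(CC[C@@H]2OC2(C)C)C1=O | intermediate
6 | methoxy hydroperoxide: 5-(1-hydroperoxy-1-methoxyethyl) analogue of 5 | CC1=CC[C@@H](C(C)(OC)OO)[C@@](C)(CC[C@@H]2OC2(C)C)C1=O | intermediate
7 | (5R,6R)-5-acetoxy-6-{2-[(2S)-3,3-dimethyloxiran-2-yl]ethyl}-2,6-dimethylcyclohex-2-en-1-one | CC1=CC[C@@H](OC(C)=O)[C@@](C)(CC[C@@H]2OC2(C)C)C1=O | intermediate
8 | (5R,6R)-6-{2-[(2S)-3,3-dimethyloxiran-2-yl]ethyl}-5-hydroxy-2,6-dimethylcyclohex-2-en-1-one | CC1=CC[C@@H](O)[C@@](C)(CC[C@@H]2OC2(C)C)C1=O | intermediate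
9 | (3S,5aR,9aR)-3-hydroxy-2,2,5a,7-tetramethyl-2,3,4,5,5a,9a-hexahydro-1-benzoxepin-6(9H)-one | CC1=CC[C@H]2OC(C)(C)[C@@H](O)CC[C@@]2(C)C1=O | intermediate
10 | C18 tert-butyldimethylsilyl ether of 9 | CC1=CC[C@H]2OC(C)(C)[C@@H](O[Si](C)(C)C(C)(C)C)CC[C@@]2(C)C1=O | intermediate
11 | epoxy ketone, C23–C24 oxirane on the face of the C15 methyl group | C[C@@]12O[C@@H]1C[C@H]1OC(C)(C)[C@@H](O[Si](C)(C)C(C)(C)C)CC[C@@]1(C)C2=O | intermediate
12 | allylic alcohol, C14=C24 alkene, C23 hydroxyl syn to the C15 methyl group | CC1=C[C@]2(C)CC[C@H](O[Si](C)(C)C(C)(C)C)C(C)(C)O[C@@H]2C[C@H]1O | intermediate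
13 | (tributylstannyl)methyl ether of 12 | CC1=C[C@]2(C)CC[C@H](O[Si](C)(C)C(C)(C)C)C(C)(C)O[C@@H]2C[C@H]1OC[Sn](CCCC)(CCCC)CCCC | intermediate
14 | homoallylic alcohol, C13 hydroxymethyl on C14 syn to the C15 methyl group, C23=C24 alkene | CC1=CC[C@H]2OC(C)(C)[C@@H](O[Si](C)(C)C(C)(C)C)CC[C@@]2(C)[C@@H]1CO | intermediate
15 | epoxy alcohol, C23–C24 oxirane syn to the hydroxymethyl group | C[C@@]12O[C@@H]1C[C@H]1OC(C)(C)[C@@H](O[Si](C)(C)C(C)(C)C)CC[C@@]1(C)[C@@H]2CO | intermediate
16 | diol, primary C13 hydroxyl and tertiary C24 hydroxyl, C18 silyl ether | OC[C@H]1[C@]2(C)CC[C@H](O[Si](C)(C)C(C)(C)C)C(C)(C)O[C@@H]2CC[C@@]1(C)O | intermediate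
17 | C13 aldehyde of 16 | O=C[C@H]1[C@]2(C)CC[C@H](O[Si](C)(C)C(C)(C)C)C(C)(C)O[C@@H]2CC[C@@]1(C)O | intermediate
18 | C24 triethylsilyl ether of 17 | O=C[C@H]1[C@]2(C)CC[C@H](O[Si](C)(C)C(C)(C)C)C(C)(C)O[C@@H]2CC[C@@]1(C)O[Si](CC)(CC)CC | intermediate
19 | (S)-(−)-limonene | CC1=CC[C@H](CC1)C(C)=C | starting material
20 | B-alkyl-9-BBN adduct of 19 | CC1=CC[C@H](CC1)C(C)CB1C2CCCC1CCC2 | intermediate
21 | 2-[(1S)-4-methylcyclohex-3-en-1-yl]propan-1-ol (both C2 epimers) | CC1=CC[C@H](CC1)C(C)CO | intermediate
22 | 2-[(1S)-4-methylcyclohex-3-en-1-yl]propanoic acid (both C2 epimers) | CC1=CC[C@H](CC1)C(C)C(O)=O | intermediate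
23 | N-methoxy-N-methyl-2-[(1S)-4-methylcyclohex-3-en-1-yl]propanamide (both C2 epimers) | CC1=CC[C@H](CC1)C(C)C(=O)N(C)OC | intermediate
24 | N-methoxy-N,2-dimethyl-2-[(1S)-4-methylcyclohex-3-en-1-yl]propanamide | CC1=CC[C@H](CC1)C(C)(C)C(=O)N(C)OC | intermediate
25 | secondary ozonide (1,2,4-trioxolane) of 24 | CC12OOC(O1)C[C@H](CC2)C(C)(C)C(=O)N(C)OC | intermediate
26 | (3S)-N-methoxy-N,2,2-trimethyl-6-oxo-3-(2-oxoethyl)heptanamide | CC(=O)CC[C@@H](CC=O)C(C)(C)C(=O)N(C)OC | intermediate
27 | 2-[(1S)-2-formyl-3-methylcyclopent-2-en-1-yl]-N-methoxy-N,2-dimethylpropanamide | CC1=C(C=O)[C@H](CC1)C(C)(C)C(=O)N(C)OC | intermediate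
28 | epoxy aldehyde, 2,3-oxirane of 27 trans to the amide side chain | C[C@@]12O[C@]1(C=O)[C@H](CC2)C(C)(C)C(=O)N(C)OC | intermediate
29 | 2-[(1S,3S)-3-hydroxy-3-methyl-2-methylidenecyclopentyl]-N-methoxy-N,2-dimethylpropanamide | C[C@]1(O)CC[C@H](C(C)(C)C(=O)N(C)OC)C1=C | intermediate
30 | B-alkyl-9-BBN adduct of 29 | C[C@]1(O)CC[C@H](C(C)(C)C(=O)N(C)OC)[C@@H]1CB1C2CCCC1CCC2 | intermediate
31 | 2-[(1S,2S,3S)-3-hydroxy-3-methyl-2-(prop-2-en-1-yl)cyclopentyl]-N-methoxy-N,2-dimethylpropanamide | C[C@]1(O)CC[C@H](C(C)(C)C(=O)N(C)OC)[C@@H]1CC=C | intermediate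
32 | 4-[(1S,2S,3S)-3-hydroxy-3-methyl-2-(prop-2-en-1-yl)cyclopentyl]-2,4-dimethylpent-1-en-3-one | C[C@]1(O)CC[C@H](C(C)(C)C(=O)C(C)=C)[C@@H]1CC=C | intermediate
33 | (1S,3aS,8aS)-1-hydroxy-1,4,4,6-tetramethyl-2,3,3a,4,8,8a-hexahydroazulen-5(1H)-one | CC1=CC[C@H]2[C@H](CC[C@]2(C)O)C(C)(C)C1=O | intermediate
34 | (1S,3aS,8aS)-1,4,4,6-tetramethyl-5-methylidene-1,2,3,3a,4,5,8,8a-octahydroazulen-1-ol | CC1=CC[C@H]2[C@H](CC[C@]2(C)O)C(C)(C)C1=C | intermediate
35 | B-alkyl-9-BBN adduct of 34 | CC1=CC[C@H]2[C@H](CC[C@]2(C)O)C(C)(C)[C@@H]1CB1C2CCCC1CCC2 | intermediate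
36 | (1S,3aS,5R,8aS)-5-(hydroxymethyl)-1,4,4,6-tetramethyl-1,2,3,3a,4,5,8,8a-octahydroazulen-1-ol | CC1=CC[C@H]2[C@H](CC[C@]2(C)O)C(C)(C)[C@@H]1CO | intermediate
37 | 1-phenyl-1H-tetrazol-5-yl sulfide of 36 at C12 | CC1=CC[C@H]2[C@H](CC[C@]2(C)O)C(C)(C)[C@@H]1CSc1nnnn1-c1ccccc1 | intermediate
38 | 1-phenyl-1H-tetrazol-5-yl sulfone of 36 at C12 | CC1=CC[C@H]2[C@H](CC[C@]2(C)O)C(C)(C)[C@@H]1CS(=O)(=O)c1nnnn1-c1ccccc1 | intermediate
39 | C12=C13 alkene joining both halves, bis-silyl ether (E drawn) | CC1=CC[C@H]2[C@H](CC[C@]2(C)O)C(C)(C)[C@@H]1/C=C/[C@H]1[C@]2(C)CC[C@H](O[Si](C)(C)C(C)(C)C)C(C)(C)O[C@@H]2CC[C@@]1(C)O[Si](CC)(CC)CC | intermediate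
40 | C12–C13 saturated bis-silyl ether of the target | CC1=CC[C@H]2[C@H](CC[C@]2(C)O)C(C)(C)[C@@H]1CC[C@H]1[C@]2(C)CC[C@H](O[Si](C)(C)C(C)(C)C)C(C)(C)O[C@@H]2CC[C@@]1(C)O[Si](CC)(CC)CC | intermediate
41 | (3S,5aS,6S,7R,9aR)-6-{2-[(1S,3aS,5R,8aS)-1-hydroxy-1,4,4,6-tetramethyl-1,2,3,3a,4,5,8,8a-octahydroazulen-5-yl]ethyl}-2,2,5a,7-tetramethyldecahydro-1-benzoxepine-3,7-diol | CC1=CC[C@H]2[C@H](CC[C@]2(C)O)C(C)(C)[C@@H]1CC[C@H]1[C@]2(C)CC[C@H](O)C(C)(C)O[C@@H]2CC[C@@]1(C)O | target

**Step count and risks**

Total step count: 33. Longest linear sequence: 18 steps (steps 16–30 then 31–33; the carvone branch, steps 1–15 then 31–33, is equally long).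

Step 6. The hydroxyl may attack C18 in the 6-exo mode, or the developing cation may undergo a hydride shift to a ketone, instead of closing the oxepane. The fallback closes the ring on the alkene instead of the oxirane and sets out from 8. Deoxygenation of the oxirane (NaI, Me3SiCl, MeCN) would give the hydroxy alkene F1. Intramolecular alkoxymercuration with Hg(OCOCF3)2, which follows Markovnikov's rule and so bonds O20 to the tertiary C19, followed by chloride exchange (NaCl) would give the organomercurial oxepane F2. Oxidative demercuration (O2, NaBH4, DMF, −10 °C) would give the oxepanol epimers F3. Dess–Martin oxidation would give the oxepanone F4. Corey–Bakshi–Shibata reduction of the unhindered C18 ketone with (R)-1-methyl-3,3-diphenyltetrahydro-1H,3H-pyrrolo[1,2-c][1,3,2]oxazaborole and BH3·SMe2 would then set the S carbinol and come back to the route at 9.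

Step 9. Hydrazone formation may be too slow at a ketone flanked by two fully substituted carbons, so that the oxirane is opened by hydrazine or the material decomposes before the transposition. The fallback reaches the same allylic alcohol by a radical fragmentation and sets out from 11. Reduction with NaBH4 (MeOH, 0 °C) would give the epoxy alcohol F5, and NaH, CS2, then MeI would give the xanthate F6. Bu3SnH with 2,2′-azobis(2-methylpropionitrile) in toluene at 80 °C would generate the C14 radical, which opens the oxirane by β-scission of the C24–O bond; the C23 oxygen radical takes up hydrogen and the sequence comes back to the route at 12 with the C23 configuration unchanged.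

Step 31. Addition of the β-branched sulfonyl anion to an aldehyde flanked by two fully substituted carbons may be slow, so that self-condensation of the sulfone or β-elimination of the silyloxy group takes over. The fallback joins the halves by carbonyl addition and deoxygenation and sets out from 36. Iodination (I2, PPh3, imidazole) would give the iodide F7. Lithium–iodine exchange with t-BuLi (3 equiv, Et2O, −78 °C, the tertiary hydroxyl as its lithium alkoxide) and addition to 18 would give the carbinol F8. 1,1′-Thiocarbonyldiimidazole would acylate only the secondary C13 hydroxyl to the thiocarbonylimidazolide F9, and Barton–McCombie reduction (Bu3SnH, 2,2′-azobis(2-methylpropionitrile), toluene, 80 °C) would come back to the route at 40.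

Further compounds
F1 | step 6 | (5R,6R)-5-hydroxy-2,6-dimethyl-6-(4-methylpent-3-en-1-yl)cyclohex-2-en-1-one | CC1=CC[C@@H](O)[C@@](C)(CCC=C(C)C)C1=O
F2 | step 6 | 3-(chloromercurio) analogue of 9 (C18 configuration undefined) | CC1=CC[C@H]2OC(C)(C)C([Hg]Cl)CC[C@@]2(C)C1=O
F3 | step 6 | C18 epimer mixture of 9 | CC1=CC[C@H]2OC(C)(C)C(O)CC[C@@]2(C)C1=O
F4 | step 6 | C18 ketone of 9 | CC1=CC[C@H]2OC(C)(C)C(=O)CC[C@@]2(C)C1=O
F5 | step 9 | C14 alcohol of 11 (epoxy alcohol, C14 configuration undefined) | C[C@@]12O[C@@H]1C[C@H]1OC(C)(C)[C@@H](O[Si](C)(C)C(C)(C)C)CC[C@@]1(C)C2O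
F6 | step 9 | S-methyl xanthate of F5 | C[C@@]12O[C@@H]1C[C@H]1OC(C)(C)[C@@H](O[Si](C)(C)C(C)(C)C)CC[C@@]1(C)C2OC(=S)SC
F7 | step 31 | C12 iodide of 36 | CC1=CC[C@H]2[C@H](CC[C@]2(C)O)C(C)(C)[C@@H]1CI
F8 | step 31 | C13 carbinol joining both halves (C13 configuration undefined) | CC1=CC[C@H]2[C@H](CC[C@]2(C)O)C(C)(C)[C@@H]1CC(O)[C@H]1[C@]2(C)CC[C@H](O[Si](C)(C)C(C)(C)C)C(C)(C)O[C@@H]2CC[C@@]1(C)O[Si](CC)(CC)CC
F9 | step 31 | C13 O-(imidazol-1-ylthiocarbonyl) derivative of F8 | CC1=CC[C@H]2[C@H](CC[C@]2(C)O)C(C)(C)[C@@H]1CC(OC(=S)n1ccnc1)[C@H]1[C@]2(C)CC[C@H](O[Si](C)(C)C(C)(C)C)C(C)(C)O[C@@H]2CC[C@@]1(C)O[Si](CC)(CC)CC
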